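**Retrosynthetic overview**
- The free tetronic acid comes from its 4-O-methyl ether. The Z-ylidene C=C is cut by a vinylogous aldol condensation into 4-methoxy-3-methylfuran-2(5H)-one and an α-methyl C20 dienal.
- The E,E-diene is cut at its central C–C bond (Heck) into a chiral C10 alkenol and an (E)-2-methylalkenyl iodide that carries the furan.
- Key step: the central CH2–CH2 bond of the C10 alkenol is made by a nickel-electrocatalytic decarboxylative coupling. The partners are (4S)-4-methylhex-5-enoic acid (from (S)-β-citronellene) and (2R)-3-bromo-2-methylpropan-1-ol, and each one brings one bought stereocentre.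
- The alkenyl iodide comes from carboalumination/iodination of 3-(pent-4-ynyl)furan, which is made by Negishi coupling of 3-bromofuran.
- No ring is formed. The furan (enters in step 3) and the butenolide (enters in step 8) are bought intact.

Assumption: the compounds marked "starting material" in the list are taken as catalogue chemicals, and the configuration is taken as drawn (both methyl-bearing carbons S, ylidene Z, diene E,E).

**Step 1**
Reactants: 1 (S)-β-citronellene, (3S)-3,7-dimethylocta-1,6-diene
Product: 3 (4S)-4-methylhex-5-enoic acid, via aldehyde 2 (not isolated)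
Conditions: O3 (1.0 equiv, metered), MeCN/H2O 9:1, 0 °C; then aq NaClO2, 0 °C → rt
Reagents that add atoms: ozone [O-][O+]=O; water O; sodium chlorite [Na+].[O-]Cl=O
Why: Chemoselective ozonolysis followed by a Pinnick-type chlorite oxidation, in which the electron-rich trisubstituted alkene reacts several times faster than the vinyl group, water turns the carbonyl oxide directly into aldehyde plus H2O2, the H2O2 scavenges HOCl so the vinyl group survives, and the stereocentre is not touched.

**Step 2**
Reactants: 3 (4S)-4-methylhex-5-enoic acid; 4 (2R)-3-bromo-2-methylpropan-1-ol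
Product: 6 (2S,6S)-2,6-dimethyloct-7-en-1-ol, via NHP ester 5 (not isolated)
Conditions: N-hydroxyphthalimide, DIC, DMA, rt, 2 h (no DMAP); then 4 (1.5 equiv), NiBr2·glyme (10 mol %), 4,4′,4″-tBu3-terpyridine (12 mol %), NaI (20 mol %), LiBr electrolyte, undivided cell, Zn(+)/RVC(−), 5 mA, 2.5 F/mol, rt
Reagents that add atoms: none
Why: Proposed new method: a Ni-electrocatalytic decarboxylative cross-electrophile coupling of an in-situ NHP ester with an unprotected β-branched primary bromo alcohol, in which the cathode holds (terpy)Ni at Ni(I), Ni(I) takes up the bromide (as iodide) by halogen abstraction/rebound to give alkyl–Ni(II), the more easily reduced NHP ester is split by single-electron transfer into CO2, phthalimide anion and the primary 3-methylpent-4-enyl radical (4-exo/5-endo closure too slow to compete), and radical capture gives a dialkyl–Ni(III) that reductively eliminates the CH2–CH2 bond, so that the two different activation modes and the set current favour cross- over homo-coupling, the tridentate ligand blocks β-hydride elimination, and both bought stereocentres (β and γ to the reacting carbons) pass through unchanged (R in 4 becomes S in 6 only by a CIP priority switch); the closest known reaction types are the Ni/Zn reductive coupling of NHP esters with alkyl bromides and the Ni-electrocatalytic doubly decarboxylative coupling of two NHP esters.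

**Step 3**
Reactants: 7 (5-iodopent-1-yn-1-yl)trimethylsilane; 8 3-bromofuran
Product: 11 3-(pent-4-yn-1-yl)furan, via alkylzinc iodide 9 (not isolated), via silylalkyne 10 (not isolated)
Conditions: Zn dust, LiCl, THF, 40 °C; then 8, Pd(OAc)2 (2 mol %), SPhos (4 mol %), rt; then K2CO3 (cat.), MeOH, rt
Reagents that add atoms: none
Why: Negishi coupling, in which LiCl-promoted zinc insertion gives a primary alkylzinc that couples with the heteroaryl bromide under Pd/SPhos faster than β-hydride elimination, and carbonate/methanol then removes the alkynyl silane in the same flask.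

**Step 4**
Reactants: 11 3-(pent-4-yn-1-yl)furan
Product: 13 3-[(4E)-5-iodo-4-methylpent-4-en-1-yl]furan, via alkenylalane 12 (not isolated)
Conditions: Me3Al (2 equiv), Cp2ZrCl2 (0.25 equiv), CH2Cl2, 0 °C → rt; then I2, THF, −30 °C
Reagents that add atoms: trimethylaluminium C[Al](C)C; iodine II
Why: Zirconium-catalysed Negishi carboalumination adds Me and Al syn across the terminal alkyne with Me on the internal carbon, and iodinolysis with retention fixes the E trisubstituted alkene.

**Step 5**
Reactants: 6 (2S,6S)-2,6-dimethyloct-7-en-1-ol; 13 3-[(4E)-5-iodo-4-methylpent-4-en-1-yl]furan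
Product: 14 (2S,6S,7E,9E)-13-(furan-3-yl)-2,6,10-trimethyltrideca-7,9-dien-1-ol
Conditions: Pd(OAc)2 (10 mol %), n-Bu4NCl, K2CO3, DMF, 40 °C
Reagents that add atoms: none
Why: Heck reaction under Jeffery conditions, in which oxidative addition of 13 occurs with retention, sterically controlled syn insertion places the alkenyl group on the terminal carbon of the α-branched alkene, and syn β-hydride elimination toward conjugation gives the 7E,9E-diene without involving the allylic stereocentre.

**Step 6**
Reactants: 14 (2S,6S,7E,9E)-13-(furan-3-yl)-2,6,10-trimethyltrideca-7,9-dien-1-ol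
Product: 15 (2S,6S,7E,9E)-13-(furan-3-yl)-2,6,10-trimethyltrideca-7,9-dienal
Conditions: Dess–Martin periodinane, CH2Cl2, 0 °C → rt; used at once
Reagents that add atoms: none
Why: The Dess–Martin oxidation is fast and non-basic, stops at the aldehyde, and neither enolises the α-methyl centre nor touches the diene or the furan.

**Step 7**
Reactants: 16 3-methyltetronic acid, 4-hydroxy-3-methylfuran-2(5H)-one
Product: 17 4-methoxy-3-methylfuran-2(5H)-one
Conditions: Me2SO4, K2CO3, acetone, reflux
Reagents that add atoms: dimethyl sulfate COS(=O)(=O)OC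
Why: O-alkylation of the vinylogous acid anion with a hard methylating agent gives the 4-methyl ether, because C-3 is already blocked by its methyl group.

**Step 8**
Reactants: 17 4-methoxy-3-methylfuran-2(5H)-one; 15 (2S,6S,7E,9E)-13-(furan-3-yl)-2,6,10-trimethyltrideca-7,9-dienal
Product: 21 (5Z)-5-[(2S,6S,7E,9E)-13-(furan-3-yl)-2,6,10-trimethyltrideca-7,9-dien-1-ylidene]-4-methoxy-3-methylfuran-2(5H)-one, via lithium dienolate 18 (not isolated), via lithium aldolate 19 (not isolated), via mesylate 20 (not isolated)
Conditions: LDA, THF, −78 °C; 15, −78 °C; MsCl, −78 → 0 °C; DBU, 0 °C → rt (short)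
Reagents that add atoms: none
Why: Vinylogous aldol condensation, in which the C-5 lithiated tetronate adds to the aldehyde at −78 °C (so the α-methyl centre is not enolised), the alkoxide is mesylated in situ, and DBU-induced E1cB elimination erases the two transient stereocentres and gives the Z-ylidene, the isomer that avoids the clash between the side chain and the 4-OMe group.

**Step 9**
Reactants: 21 (5Z)-5-[(2S,6S,7E,9E)-13-(furan-3-yl)-2,6,10-trimethyltrideca-7,9-dien-1-ylidene]-4-methoxy-3-methylfuran-2(5H)-one
Product: 23 (5Z)-5-[(2S,6S,7E,9E)-13-(furan-3-yl)-2,6,10-trimethyltrideca-7,9-dien-1-ylidene]-4-hydroxy-3-methylfuran-2(5H)-one (CNP0389221.1), via lithium tetronate 22 (not isolated)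
Conditions: n-PrSH, n-BuLi, HMPA/THF, 0 °C → rt; then 1 M HCl
Reagents that add atoms: none
Why: SN2 demethylation of the vinylogous methyl ester by a soft thiolate releases the stabilised tetronate anion, which is protonated on work-up, and no stereocentre or alkene is touched.

**Compound list**
1 | (S)-β-citronellene, (3S)-3,7-dimethylocta-1,6-diene | C=C[C@@H](C)CCC=C(C)C | starting material
2 | (4S)-4-methylhex-5-enal | C=C[C@@H](C)CCC=O | intermediate
3 | (4S)-4-methylhex-5-enoic acid | C=C[C@@H](C)CCC(=O)O | intermediate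
4 | (2R)-3-bromo-2-methylpropan-1-ol | OC[C@@H](C)CBr | starting material
5 | 1,3-dioxoisoindolin-2-yl (4S)-4-methylhex-5-enoate | C=C[C@@H](C)CCC(=O)ON1C(=O)c2ccccc2C1=O | intermediate
6 | (2S,6S)-2,6-dimethyloct-7-en-1-ol | OC[C@@H](C)CCC[C@H](C)C=C | intermediate
7 | (5-iodopent-1-yn-1-yl)trimethylsilane | C[Si](C)(C)C#CCCCI | starting material
8 | 3-bromofuran | Brc1ccoc1 | starting material
9 | [5-(trimethylsilyl)pent-4-yn-1-yl]zinc iodide | C[Si](C)(C)C#CCCC[Zn]I | intermediate
10 | [5-(furan-3-yl)pent-1-yn-1-yl]trimethylsilane | C[Si](C)(C)C#CCCCc1ccoc1 | intermediate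
11 | 3-(pent-4-yn-1-yl)furan | C#CCCCc1ccoc1 | intermediate
12 | [(1E)-5-(furan-3-yl)-2-methylpent-1-en-1-yl]dimethylaluminium | C[Al](C)/C=C(\C)CCCc1ccoc1 | intermediate
13 | 3-[(4E)-5-iodo-4-methylpent-4-en-1-yl]furan | I/C=C(\C)CCCc1ccoc1 | intermediate
14 | (2S,6S,7E,9E)-13-(furan-3-yl)-2,6,10-trimethyltrideca-7,9-dien-1-ol | OC[C@@H](C)CCC[C@H](C)/C=C/C=C(\C)CCCc1ccoc1 | intermediate
15 | (2S,6S,7E,9E)-13-(furan-3-yl)-2,6,10-trimethyltrideca-7,9-dienal | O=C[C@@H](C)CCC[C@H](C)/C=C/C=C(\C)CCCc1ccoc1 | intermediate
16 | 3-methyltetronic acid, 4-hydroxy-3-methylfuran-2(5H)-one | CC1=C(O)COC1=O | starting material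
17 | 4-methoxy-3-methylfuran-2(5H)-one | CC1=C(OC)COC1=O | intermediate
18 | lithium 4-methoxy-3-methylfuran-2-olate | [Li+].Cc1c([O-])occ1OC | intermediate
19 | lithium aldolate of 17 and 15 (epimers at C-5 and the carbinol carbon) | [Li+].COC1=C(C)C(=O)OC1C([O-])[C@@H](C)CCC[C@H](C)/C=C/C=C(\C)CCCc2ccoc2 | intermediate
20 | methanesulfonate of the aldol (epimers at C-5 and the carbinol carbon) | COC1=C(C)C(=O)OC1C(OS(C)(=O)=O)[C@@H](C)CCC[C@H](C)/C=C/C=C(\C)CCCc2ccoc2 | intermediate
21 | (5Z)-5-[(2S,6S,7E,9E)-13-(furan-3-yl)-2,6,10-trimethyltrideca-7,9-dien-1-ylidene]-4-methoxy-3-methylfuran-2(5H)-one | CC1=C(OC)/C(=C/[C@@H](C)CCC[C@H](C)/C=C/C=C(\C)CCCc2ccoc2)OC1=O | intermediate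
22 | lithium salt of 23 | [Li+].CC1=C([O-])/C(=C/[C@@H](C)CCC[C@H](C)/C=C/C=C(\C)CCCc2ccoc2)OC1=O | intermediate
23 | (5Z)-5-[(2S,6S,7E,9E)-13-(furan-3-yl)-2,6,10-trimethyltrideca-7,9-dien-1-ylidene]-4-hydroxy-3-methylfuran-2(5H)-one | CC1=C(O)/C(=C/[C@@H](C)CCC[C@H](C)/C=C/C=C(\C)CCCc2ccoc2)OC1=O | target

**Step count**
- Total step count: 9.
- Longest linear sequence: 6 (steps 1, 2, 5, 6, 8, 9).

**Steps most likely to fail**

**Step 2 (the new coupling).**
- Risks: homodimer formation, Ni–H migration of the vinyl group, and acyl transfer from 5 to the free hydroxyl of 4.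
- The fallback uses known chemistry, sets out from 3 and comes back at 6.
- Acid 3 is put through a mixed Kolbe electrolysis (Pt/Pt, MeOH, about 5% neutralised, high current density, 10–20 °C). The co-acid, in three- to four-fold excess, is purchased (3S)-4-methoxy-3-methyl-4-oxobutanoic acid F1.
- This gives methyl (2S,6S)-2,6-dimethyloct-7-enoate F2. It is easily separated by polarity from the hydrocarbon and diester homodimers.
- LiAlH4 reduction of F2 gives 6.

**Step 5 (Heck on an unactivated alkene).**
- Risks: branched regioisomer and Pd–H isomerisation of the diene.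
- The fallback sets out from 6, keeps 13 as the partner, and comes back at 14.
- Cross-metathesis of 6 with vinylboronic acid pinacol ester (Hoveyda–Grubbs II, CH2Cl2, 40 °C) gives (2S,6S,7E)-2,6-dimethyl-8-(4,4,5,5-tetramethyl-1,3,2-dioxaborolan-2-yl)oct-7-en-1-ol F3.
- F3 is joined to 13 by a Suzuki–Miyaura coupling (Pd(PPh3)4, K3PO4, THF/H2O), with retention at both alkenes.

**Step 9 (thiolate demethylation).**
- Risks: conjugate addition of thiolate to the ylidene and a low yield on the polyene.
- The fallback replaces the methyl ether with a fluoride-labile group. It sets out from 16, uses 15, and comes back at 23.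
- Mitsunobu O-alkylation of 16 with 2-(trimethylsilyl)ethanol (PPh3, DIAD) gives 3-methyl-4-[2-(trimethylsilyl)ethoxy]furan-2(5H)-one F4.
- Lithiation with LDA and addition to 15 gives the aldol F5.
- MsCl/Et3N gives its methanesulfonate F6.
- DBU gives the (5Z)-ylidene 2-(trimethylsilyl)ethyl ether F7.
- TBAF in THF at 0 °C followed by acidic work-up releases 23.

**Further compounds**
F1 | step 2 | (3S)-4-methoxy-3-methyl-4-oxobutanoic acid (purchased co-acid) | COC(=O)[C@@H](C)CC(=O)O
F2 | step 2 | methyl (2S,6S)-2,6-dimethyloct-7-enoate | COC(=O)[C@@H](C)CCC[C@H](C)C=C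
F3 | step 5 | (2S,6S,7E)-2,6-dimethyl-8-(4,4,5,5-tetramethyl-1,3,2-dioxaborolan-2-yl)oct-7-en-1-ol | OC[C@@H](C)CCC[C@H](C)/C=C/B1OC(C)(C)C(C)(C)O1
F4 | step 9 | 3-methyl-4-[2-(trimethylsilyl)ethoxy]furan-2(5H)-one | CC1=C(OCC[Si](C)(C)C)COC1=O
F5 | step 9 | aldol of F4 and 15 (epimers at C-5 and the carbinol carbon) | CC1=C(OCC[Si](C)(C)C)C(OC1=O)C(O)[C@@H](C)CCC[C@H](C)/C=C/C=C(\C)CCCc2ccoc2
F6 | step 9 | methanesulfonate of F5 | CC1=C(OCC[Si](C)(C)C)C(OC1=O)C(OS(C)(=O)=O)[C@@H](C)CCC[C@H](C)/C=C/C=C(\C)CCCc2ccoc2
F7 | step 9 | (5Z)-5-[(2S,6S,7E,9E)-13-(furan-3-yl)-2,6,10-trimethyltrideca-7,9-dien-1-ylidene]-3-methyl-4-[2-(trimethylsilyl)ethoxy]furan-2(5H)-one | CC1=C(OCC[Si](C)(C)C)/C(=C/[C@@H](C)CCC[C@H](C)/C=C/C=C(\C)CCCc2ccoc2)OC1=O
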